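## Structural features

The target is a 2,3-dihydro-1,4-benzodioxine: an aromatic ring A fused through C4a and C8a to a dioxane ring B (O1, C2, C3, O4). C2 carries the 3,4,5-trimethoxyphenyl ring C and C3 a methyl group. Ring A carries a methoxy group on C5, next to the O4-bearing C4a, and an (E)-3-oxoprop-1-enyl chain on C7, para to C4a. C2 and C3 are adjacent stereocentres, both R, with aryl and methyl trans; neither is next to a carbonyl group in the target, so neither can be corrected by late equilibration. The fragile groups are the enal (Michael acceptor, reducible, attacked by organoaluminium reagents), the C2–O1 bond (benzylic to an electron-rich arene, ionisable by acid) and the electron-rich rings (strong oxidants). The difficulty is threefold: the absolute configuration at C2, the trans relation to C3, and placing the two different carbons on the right oxygens, since O1 (meta to the side chain) and O4 (para to it) are chemically similar. The key step uses the fact that O1–C8a–C4a–O4 is a catechol: oxidised to the o-quinone it is a four-atom heterodiene O=C8a–C4a=O, while C2, C3 and ring C map onto the two carbons of an arylketene. The C7 substituent, para to the C4a oxygen, tells the two quinone oxygens apart.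

## Logic of the disconnections

The C=C bond of the C7 side chain of 14 is cut first, leading back to 13 and a two-carbon formyl ylide. The enal would not survive hydride or organoaluminium reagents, so it is made last; the cut removes the only alkene and leaves a plain aromatic aldehyde. The forward olefination must give the E alkene and stop after one homologation.

No skeletal bond is cut between 13 and 11: the aldehyde is traced through 12 to the methyl ester. C7 has to travel as an ester, because an electron-withdrawing group para to O4 steers the ring-forming step and an ester, unlike an aldehyde, tolerates the enolate, the hydride and the trimethylaluminium used earlier. The price is two redox steps, which must leave the benzylic C2–O1 ether untouched.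

The C3–CH3 bond of 11 is cut, giving the C3 acetate 9, which is ionised in the flask to 10. This makes the C3 stereocentre a consequence of C2 and leaves only a methyl nucleophile to be added. The forward step demands delivery of methyl to the face of 10 opposite ring C and no migration of the C2 hydrogen.

The C3–OAc and C3–H bonds of 9 are traced back, through 8, to the lactone carbonyl of 7, so that the carbonyl carbon serves as C3 at a higher oxidation level. The forward step must reduce the aryl lactone and not the C7 ester, and must trap the hemiacetal before ring B opens to an aldehyde that would let C2 epimerise.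

Ring B of 7 is cut at O1–C2 and O4–C3, giving 4 and, through 6 and 5, the acid chloride 2. This is the largest simplification: one catalytic step takes two flat, achiral components to ring B with C2 in place. The demands are high: the enolate carbon must bond to the oxygen on C8a and not to the C4a oxygen or a ring carbon, one enolate face must be used, and 7 must survive its own formation. Blocking the free positions of 4 with halogens was considered and rejected, because ortho substituents would twist the ester out of conjugation and remove the regiochemical control.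

4 is the two-electron oxidation product of 3, and 2 is the activated form of 1; no skeletal bond is involved. 1 and 3 are commercial and already carry every oxygen substituent of rings C and A in its final position. Forward, 4 must be made dry and free of oxidant and used at once, and 2 must be free of acid.

## Other disconnections considered

Alternative 1: The cuts are C2–C3 and C2–aryl, with O1–C8a left for a later aryl etherification.
- **Forward key step:** the (1S)-1-aryloxyethyl boronic ester A1, whose chiral dicyclohexylethanediol ester directs both events, would take up LiCHCl2 (1,2-shift of the aryloxyethyl group from boron to carbon, forming C2–C3). The 3,4,5-trimethoxyphenyl Grignard reagent would then trigger a second 1,2-shift with loss of chloride (forming C2–aryl) to give A2. Oxidation of the C–B bond, CuI-mediated closure of O1–C8a at the aryl bromide, acetal hydrolysis and the same olefination would follow.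
- **In its favour:** both stereocentres are under reagent control through stereospecific shifts, the two oxygens are distinguished by construction, and no intermediate has an acidic stereocentre. On these three points it is equal to or better than the chosen plan.
- **Against it here:** A2 and the chloro boronate before it hold boron β to an aryloxide, an arrangement prone to β-elimination, especially in the ate complex. It needs a stoichiometric chiral diol, LiCHCl2 at very low temperature and an acetal for the aldehyde, and ring B closes only several steps later.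
- **Comparison:** roughly ten linear steps against seven. The chosen plan is catalytic in its chiral agent and forms ring B and C2 together, but leaves C3 to substrate control, where Alternative 1 is stronger.

Alternative 2: The cut is O1–C2 alone, opening ring B to the phenol A3, a 1-arylpropan-2-yl aryl ether whose only stereocentre (the future C3) would come from the chiral pool.
- **Forward key step:** DDQ would take hydride from the CH2 group benzylic to ring C and the C8a hydroxyl would capture the cation, giving A4, which has the same structure as 13.
- **In its favour:** C3 would be set by an SN2 etherification of predictable outcome, the aldehyde is present from the start so the two redox steps disappear, and no activated ester or acidic stereocentre occurs. The route would be about five steps; on step economy and security of C3 it is better than the chosen plan.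
- **Against it here:** C2 rests on substrate control alone (capture anti to the C3 methyl). The 3,4,5-trimethoxybenzyl position is a poorer hydride donor than a 4-methoxybenzyl one, because the flanking methoxy groups twist the para oxygen out of conjugation. The free phenol of A3 is itself oxidisable by DDQ, and the C2–H of A4 is more activated than the CH2 of A3, so over-oxidation competes.
- **Comparison:** the step is a two-electron oxidation followed by cation capture, with C2 only relayed from C3. The chosen key step sets C2 directly by catalyst control and pays for that with about three more steps.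

Alternative 3: The cuts are O1–C2 and C2–C3, contracting ring B to the racemic 2-methyl-1,3-benzodioxole A5 and leaving C2 and ring C as the carbene from the aryldiazomethane A6.
- **Forward key step:** a dirhodium tetracarboxylate such as Rh2(OAc)4, or a chiral analogue, would generate the carbene. The acetal oxygen meta to the ester would form an oxonium ylide, and a [1,2]-shift of the acetal carbon to the carbene carbon would give A7, identical with 11.
- **In its favour:** A5 is one acetalisation from 3, the step forms two ring bonds and both stereocentres at once, and 11 would be reached in about three steps instead of five. The regiochemical preference also points the right way, since the oxygen not conjugated with the ester is the more basic. On convergence and step count it is clearly better.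
- **Against it here:** A6 is a donor-only, electron-rich diazo compound, hazardous to handle, whose carbene dimerises readily. Aryl ether oxygens are weak ylide formers, and rings A and C offer competing cyclopropanation sites. The [1,2]-shift runs through a radical or ion pair and the migrating carbon is racemic, so nothing in the substrate fixes either new centre or the trans relation; enantiocontrol would have to come entirely from the catalyst and survive the shift.
- **Comparison:** the chosen plan is longer, but each stereocentre has an identifiable controlling element.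

Key step: step 3

Remark on naming: the ring numbering O1, C2 (aryl), C3 (methyl), O4, C5 (OMe), C7 (side chain) is kept in every benzodioxine name below, including substituent-prefix names.

Assumption: benzoylquinidine is taken to give the (2R) lactone, by analogy with the enolate face it exposes to other electrophiles; if the opposite sense were found, benzoylquinine would be used and nothing else would change.

## Route

Step 1
Reactants: 1 (3,4,5-trimethoxyphenyl)acetic acid
Product: 2 (3,4,5-trimethoxyphenyl)acetyl chloride
Conditions: (COCl)2 (1.2 equiv), DMF (cat.), CH2Cl2, 0 °C to rt; evaporation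
Reagents that add atoms: oxalyl chloride, O=C(Cl)C(Cl)=O
Why: Acyl chloride formation through the chloroiminium (Vilsmeier-type) species from DMF and oxalyl chloride; the by-products are gases, so 2 should be obtained acid-free after evaporation and is used directly.

Step 2
Reactants: 3 methyl 3,4-dihydroxy-5-methoxybenzoate
Product: 4 methyl 5-methoxy-3,4-dioxocyclohexa-1,5-diene-1-carboxylate
Conditions: Ag2O (2.5 equiv), MgSO4, THF, 0 °C, dark; filtration under argon, solution used at once
Reagents that add atoms: none
Why: Two-electron oxidation of a catechol to the o-quinone by Ag2O under anhydrous neutral conditions; the solid oxidant and the silver formed are filtered off so no oxidant enters step 3, and the solution is used at once because an o-quinone with free ring positions dimerises on standing.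

Step 3
Reactants: 2 (3,4,5-trimethoxyphenyl)acetyl chloride; 4 methyl 5-methoxy-3,4-dioxocyclohexa-1,5-diene-1-carboxylate
Product: 7 methyl (2R)-5-methoxy-3-oxo-2-(3,4,5-trimethoxyphenyl)-2,3-dihydro-1,4-benzodioxine-7-carboxylate, via arylketene 5 (not isolated), via quinidinium enolate 6 (not isolated)
Conditions: benzoylquinidine (10 mol %), iPr2NEt (1.05 equiv), THF, −78 °C, slow addition of 2; cold filtration through silica
Reagents that add atoms: none
Why: iPr2NEt and the alkaloid dehydrohalogenate 2 to the arylketene 5, and the quinuclidine nitrogen of benzoylquinidine adds to it to give the Z-configured zwitterionic ammonium enolate 6. The enolate carbon of 6 attacks the oxygen on C8a of the electron-poor heterodiene O=C8a–C4a=O of 4, which aromatises ring A, and the C4a phenoxide so formed attacks the acylammonium carbon in a 6-exo-trig acyl substitution that closes ring B as the lactone and releases the catalyst. The closest known reaction type is the cinchona-alkaloid-catalysed inverse-electron-demand [4+2] cycloaddition of in situ ketene enolates with tetrahalo-o-quinones, applied here to a less electron-poor quinone. The new stereocentre C2 is under catalyst control: the benzoate and quinoline of the alkaloid shield one enolate face, and the (2R) lactone is expected by analogy with other electrophile captures of benzoylquinidine-bound enolates. The step needs regioselection between the two quinone oxygens, and the C7 ester secures it, because only attack at the C8a oxygen leaves a phenoxide (on C4a) conjugated with the para ester. It also needs O-attack over C-attack; the ester lowers the acceptor orbital of the heterodiene and O-attack aromatises directly, but the open C6 and C8 positions make conjugate C-addition the main competing path. 7 is worked up cold and without base because its C2–H, flanked by an aryl group and an activated ester, is acidic.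

Step 4
Reactants: 7 methyl (2R)-5-methoxy-3-oxo-2-(3,4,5-trimethoxyphenyl)-2,3-dihydro-1,4-benzodioxine-7-carboxylate
Product: 9 methyl (2R)-3-(acetyloxy)-5-methoxy-2-(3,4,5-trimethoxyphenyl)-2,3-dihydro-1,4-benzodioxine-7-carboxylate (C3 epimers), via aluminium hemiacetal 8 (not isolated)
Conditions: iBu2AlH (1.1 equiv), CH2Cl2, −78 °C; then pyridine, DMAP, Ac2O, −78 to 0 °C
Reagents that add atoms: acetic anhydride, CC(=O)OC(C)=O
Why: One-pot reductive acetylation of a lactone: the aryl lactone carbonyl, an activated phenolic ester, takes up hydride far faster than the methyl benzoate, and the tetrahedral aluminium hemiacetal 8 persists at −78 °C and is O-acetylated in place, so the ring-opened α-aryl aldehyde that would let C2 epimerise is never set free; the C3 acetal centre forms as a mixture that converges in step 5.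

Step 5
Reactants: 9 methyl (2R)-3-(acetyloxy)-5-methoxy-2-(3,4,5-trimethoxyphenyl)-2,3-dihydro-1,4-benzodioxine-7-carboxylate
Product: 11 methyl (2R,3R)-5-methoxy-3-methyl-2-(3,4,5-trimethoxyphenyl)-2,3-dihydro-1,4-benzodioxine-7-carboxylate, via oxocarbenium ion 10 (not isolated)
Conditions: AlMe3 (3 equiv), CH2Cl2, −78 to 0 °C
Reagents that add atoms: trimethylaluminium, C[Al](C)C
Why: Lewis-acid-mediated substitution of a cyclic α-acetoxy ether by a trialkylaluminium (C-glycosylation type): AlMe3 ionises the acetate to the oxocarbenium ion 10 and the aluminate transfers methyl; ring B of 10 is flattened by the fused arene and the O4=C3 bond, the C2 aryl group projects over one face, and methyl should enter on the other, giving the trans product and hence 3R; the C7 ester is inert to AlMe3 at this temperature.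

Step 6
Reactants: 11 methyl (2R,3R)-5-methoxy-3-methyl-2-(3,4,5-trimethoxyphenyl)-2,3-dihydro-1,4-benzodioxine-7-carboxylate
Product: 12 [(2R,3R)-5-methoxy-3-methyl-2-(3,4,5-trimethoxyphenyl)-2,3-dihydro-1,4-benzodioxin-7-yl]methanol
Conditions: iBu2AlH (2.5 equiv), CH2Cl2, −78 to 0 °C; Rochelle salt work-up
Reagents that add atoms: none
Why: Reduction of an aromatic methyl ester to the benzylic alcohol with two hydride equivalents; nothing else in 11 is reducible and the benzylic C2–O1 ether is stable to iBu2AlH at low temperature.

Step 7
Reactants: 12 [(2R,3R)-5-methoxy-3-methyl-2-(3,4,5-trimethoxyphenyl)-2,3-dihydro-1,4-benzodioxin-7-yl]methanol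
Product: 13 (2R,3R)-5-methoxy-3-methyl-2-(3,4,5-trimethoxyphenyl)-2,3-dihydro-1,4-benzodioxine-7-carbaldehyde
Conditions: MnO2 (activated, excess), CH2Cl2, rt
Reagents that add atoms: none
Why: Heterogeneous MnO2 oxidation, selective for benzylic alcohols, stops at the aldehyde and should not touch the C2–H of the benzylic ether or the electron-rich rings.

Step 8
Reactants: 13 (2R,3R)-5-methoxy-3-methyl-2-(3,4,5-trimethoxyphenyl)-2,3-dihydro-1,4-benzodioxine-7-carbaldehyde
Product: 14 (2E)-3-[(2R,3R)-5-methoxy-3-methyl-2-(3,4,5-trimethoxyphenyl)-2,3-dihydro-1,4-benzodioxin-7-yl]prop-2-enal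
Conditions: Ph3P=CHCHO (1.3 equiv), toluene, 80 °C
Reagents that add atoms: (triphenylphosphoranylidene)acetaldehyde, O=CC=P(c1ccccc1)(c1ccccc1)c1ccccc1
Why: Wittig olefination with a stabilised formyl ylide should give the E enal; the aromatic aldehyde is more electrophilic than the conjugated product, so one homologation should dominate with a small excess of ylide, and neither stereocentre is acidic.

## Compound list

1 | (3,4,5-trimethoxyphenyl)acetic acid | COc1cc(CC(=O)O)cc(OC)c1OC | starting material
2 | (3,4,5-trimethoxyphenyl)acetyl chloride | COc1cc(CC(Cl)=O)cc(OC)c1OC | intermediate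
3 | methyl 3,4-dihydroxy-5-methoxybenzoate | COC(=O)c1cc(O)c(O)c(OC)c1 | starting material
4 | methyl 5-methoxy-3,4-dioxocyclohexa-1,5-diene-1-carboxylate | COC(=O)C1=CC(=O)C(=O)C(OC)=C1 | intermediate
5 | (3,4,5-trimethoxyphenyl)ketene | COc1cc(C=C=O)cc(OC)c1OC | intermediate
6 | (Z)-1-(O-benzoylquinidin-1-ium-1-yl)-2-(3,4,5-trimethoxyphenyl)ethen-1-olate | COc1ccc2nccc([C@@H]([C@H]3C[C@@H]4CC[N+]3(C[C@@H]4C=C)/C([O-])=C/c3cc(OC)c(OC)c(OC)c3)OC(=O)c3ccccc3)c2c1 | intermediate
7 | methyl (2R)-5-methoxy-3-oxo-2-(3,4,5-trimethoxyphenyl)-2,3-dihydro-1,4-benzodioxine-7-carboxylate | COC(=O)c1cc(OC)c2OC(=O)[C@@H](c3cc(OC)c(OC)c(OC)c3)Oc2c1 | intermediate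
8 | methyl (2R)-3-{[bis(2-methylpropyl)alumanyl]oxy}-5-methoxy-2-(3,4,5-trimethoxyphenyl)-2,3-dihydro-1,4-benzodioxine-7-carboxylate (C3 epimers) | COC(=O)c1cc(OC)c2OC(O[Al](CC(C)C)CC(C)C)[C@@H](c3cc(OC)c(OC)c(OC)c3)Oc2c1 | intermediate
9 | methyl (2R)-3-(acetyloxy)-5-methoxy-2-(3,4,5-trimethoxyphenyl)-2,3-dihydro-1,4-benzodioxine-7-carboxylate (C3 epimers) | COC(=O)c1cc(OC)c2OC(OC(C)=O)[C@@H](c3cc(OC)c(OC)c(OC)c3)Oc2c1 | intermediate
10 | (2R)-5-methoxy-7-(methoxycarbonyl)-2-(3,4,5-trimethoxyphenyl)-2H-1,4-benzodioxin-4-ium acetoxy(trimethyl)aluminate | COC(=O)c1cc(OC)c2[O+]=C[C@@H](c3cc(OC)c(OC)c(OC)c3)Oc2c1.CC(=O)O[Al-](C)(C)C | intermediate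
11 | methyl (2R,3R)-5-methoxy-3-methyl-2-(3,4,5-trimethoxyphenyl)-2,3-dihydro-1,4-benzodioxine-7-carboxylate | COc1cc([C@H]2Oc3cc(C(=O)OC)cc(OC)c3O[C@@H]2C)cc(OC)c1OC | intermediate
12 | [(2R,3R)-5-methoxy-3-methyl-2-(3,4,5-trimethoxyphenyl)-2,3-dihydro-1,4-benzodioxin-7-yl]methanol | COc1cc([C@H]2Oc3cc(CO)cc(OC)c3O[C@@H]2C)cc(OC)c1OC | intermediate
13 | (2R,3R)-5-methoxy-3-methyl-2-(3,4,5-trimethoxyphenyl)-2,3-dihydro-1,4-benzodioxine-7-carbaldehyde | COc1cc([C@H]2Oc3cc(C=O)cc(OC)c3O[C@@H]2C)cc(OC)c1OC | intermediate
14 | (2E)-3-[(2R,3R)-5-methoxy-3-methyl-2-(3,4,5-trimethoxyphenyl)-2,3-dihydro-1,4-benzodioxin-7-yl]prop-2-enal | COc1cc([C@H]2Oc3cc(/C=C/C=O)cc(OC)c3O[C@@H]2C)cc(OC)c1OC | target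

## Step count and least certain steps

Total step count: 8. Longest linear sequence: 7 steps (3 to 14 through steps 2 to 8; equally 1 to 14 through steps 1 and 3 to 8).

**Step 3 (key step).**
- What may go wrong: conjugate addition of the enolate carbon to an open ring carbon (C6 or C8) of the quinone, or bonding to the C4a oxygen, because 4 is far less electron-poor and less substituted than the tetrahaloquinones on which the reaction type rests. Dimerisation of 4 before it is intercepted and loss of the C2 configuration by enolisation of 7 in the presence of amine are further risks.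
- Fallback (sets out from 3 and 1, returns at 7): ring B is assembled stepwise by a carbene O–H insertion.
  - The C4 hydroxyl of 3, para to the ester and the more acidic, is benzylated (BnBr, KHCO3, DMF) to methyl 4-(benzyloxy)-3-hydroxy-5-methoxybenzoate F1.
  - 1 is esterified (MeOH, H2SO4) to methyl (3,4,5-trimethoxyphenyl)acetate F2, and diazo transfer (4-acetamidobenzenesulfonyl azide, DBU, MeCN) gives methyl diazo(3,4,5-trimethoxyphenyl)acetate F3.
  - Enantioselective insertion of the carbene from F3 into the O–H bond of F1 (Pd(PhCN)2Cl2, chiral spiro-bisoxazoline ligand, NaB[3,5-(CF3)2C6H3]4) should give methyl 4-(benzyloxy)-3-methoxy-5-[(1R)-2-methoxy-2-oxo-1-(3,4,5-trimethoxyphenyl)ethoxy]benzoate F4.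
  - Brief hydrogenolysis (H2, Pd/C, EtOAc), which should spare the hindered, ester-deactivated C2–O bond, frees methyl 4-hydroxy-3-methoxy-5-[(1R)-2-methoxy-2-oxo-1-(3,4,5-trimethoxyphenyl)ethoxy]benzoate F5, which is lactonised (TsOH, toluene) to 7.

**Step 5.**
- What may go wrong: poor facial selectivity at the nearly planar oxocarbenium ion, delivery of methyl on the side of the departing acetate within a tight ion pair, or a 1,2-hydride shift from C2 that moves the charge to the doubly stabilised benzylic position and scrambles the skeleton.
- Fallback (sets out from 3, returns at 11): the methyl-bearing centre is taken from the chiral pool and the aryl-bearing centre is closed last.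
  - Mitsunobu etherification of the more acidic C4 hydroxyl of 3 with ethyl (S)-lactate (PPh3, diisopropyl azodicarboxylate, THF) should proceed with inversion to methyl 4-{[(2R)-1-ethoxy-1-oxopropan-2-yl]oxy}-3-hydroxy-5-methoxybenzoate F6.
  - Acid-catalysed lactonisation (TsOH, toluene, reflux) gives methyl (3R)-5-methoxy-3-methyl-2-oxo-2,3-dihydro-1,4-benzodioxine-7-carboxylate F7.
  - iBu2AlH (1.1 equiv, −78 °C) gives the lactol methyl (3R)-2-hydroxy-5-methoxy-3-methyl-2,3-dihydro-1,4-benzodioxine-7-carboxylate F8.
  - (3,4,5-Trimethoxyphenyl)magnesium bromide (2.2 equiv, THF, −78 to 0 °C) adds to the ring-opened aldehyde to give methyl 3-hydroxy-4-{[(2R)-1-hydroxy-1-(3,4,5-trimethoxyphenyl)propan-2-yl]oxy}-5-methoxybenzoate F9 as a mixture of carbinol epimers.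
  - A sulfonic acid resin (Amberlyst 15, CH2Cl2) ionises the benzylic alcohol of F9, and capture by the phenol anti to the methyl group should converge both epimers on 11.

**Step 4.**
- What may go wrong: collapse of the aluminium hemiacetal with loss of the good aryloxide leaving group before acetylation, followed by over-reduction of the freed aldehyde or epimerisation at C2; attack of hydride on the C7 ester is a lesser concern.
- Fallback (sets out from 7, returns at 9): the reduction is done on a ring-opened amide whose chelated tetrahedral intermediate cannot collapse.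
  - N,O-dimethylhydroxylamine (THF, 0 °C) opens the activated lactone to methyl 4-hydroxy-3-methoxy-5-{(1R)-2-[methoxy(methyl)amino]-2-oxo-1-(3,4,5-trimethoxyphenyl)ethoxy}benzoate F10.
  - iBu2AlH (2.2 equiv, −78 °C) and neutral work-up should give the aldehyde, which closes onto the neighbouring phenol as methyl (2R)-3-hydroxy-5-methoxy-2-(3,4,5-trimethoxyphenyl)-2,3-dihydro-1,4-benzodioxine-7-carboxylate F11.
  - Acetylation (Ac2O, pyridine, 0 °C) gives 9.

**Step 8.**
- What may go wrong: a second olefination of the product enal, giving the dienal, and incomplete conversion of the electron-rich aldehyde.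
- Fallback (sets out from 13, returns at 14): the two carbons are added at the ester oxidation level.
  - Horner–Wadsworth–Emmons reaction with triethyl phosphonoacetate (LiCl, DBU, MeCN) gives ethyl (2E)-3-[(2R,3R)-5-methoxy-3-methyl-2-(3,4,5-trimethoxyphenyl)-2,3-dihydro-1,4-benzodioxin-7-yl]prop-2-enoate F12.
  - iBu2AlH (CH2Cl2, −78 °C) reduces it to (2E)-3-[(2R,3R)-5-methoxy-3-methyl-2-(3,4,5-trimethoxyphenyl)-2,3-dihydro-1,4-benzodioxin-7-yl]prop-2-en-1-ol F13.
  - MnO2 (CH2Cl2, rt) oxidises F13 to 14.

## Further compounds

F1 | step 3 | methyl 4-(benzyloxy)-3-hydroxy-5-methoxybenzoate | COC(=O)c1cc(O)c(OCc2ccccc2)c(OC)c1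
F2 | step 3 | methyl (3,4,5-trimethoxyphenyl)acetate | COC(=O)Cc1cc(OC)c(OC)c(OC)c1
F3 | step 3 | methyl diazo(3,4,5-trimethoxyphenyl)acetate | COC(=O)C(=[N+]=[N-])c1cc(OC)c(OC)c(OC)c1
F4 | step 3 | methyl 4-(benzyloxy)-3-methoxy-5-[(1R)-2-methoxy-2-oxo-1-(3,4,5-trimethoxyphenyl)ethoxy]benzoate | COC(=O)[C@H](Oc1cc(C(=O)OC)cc(OC)c1OCc1ccccc1)c1cc(OC)c(OC)c(OC)c1
F5 | step 3 | methyl 4-hydroxy-3-methoxy-5-[(1R)-2-methoxy-2-oxo-1-(3,4,5-trimethoxyphenyl)ethoxy]benzoate | COC(=O)[C@H](Oc1cc(C(=O)OC)cc(OC)c1O)c1cc(OC)c(OC)c(OC)c1
F6 | step 5 | methyl 4-{[(2R)-1-ethoxy-1-oxopropan-2-yl]oxy}-3-hydroxy-5-methoxybenzoate | CCOC(=O)[C@@H](C)Oc1c(O)cc(C(=O)OC)cc1OC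
F7 | step 5 | methyl (3R)-5-methoxy-3-methyl-2-oxo-2,3-dihydro-1,4-benzodioxine-7-carboxylate | COC(=O)c1cc(OC)c2O[C@H](C)C(=O)Oc2c1
F8 | step 5 | methyl (3R)-2-hydroxy-5-methoxy-3-methyl-2,3-dihydro-1,4-benzodioxine-7-carboxylate (C2 epimers) | COC(=O)c1cc(OC)c2O[C@H](C)C(O)Oc2c1
F9 | step 5 | methyl 3-hydroxy-4-{[(2R)-1-hydroxy-1-(3,4,5-trimethoxyphenyl)propan-2-yl]oxy}-5-methoxybenzoate (carbinol epimers) | COC(=O)c1cc(O)c(O[C@H](C)C(O)c2cc(OC)c(OC)c(OC)c2)c(OC)c1
F10 | step 4 | methyl 4-hydroxy-3-methoxy-5-{(1R)-2-[methoxy(methyl)amino]-2-oxo-1-(3,4,5-trimethoxyphenyl)ethoxy}benzoate | CON(C)C(=O)[C@H](Oc1cc(C(=O)OC)cc(OC)c1O)c1cc(OC)c(OC)c(OC)c1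
F11 | step 4 | methyl (2R)-3-hydroxy-5-methoxy-2-(3,4,5-trimethoxyphenyl)-2,3-dihydro-1,4-benzodioxine-7-carboxylate (C3 epimers) | COC(=O)c1cc(OC)c2OC(O)[C@@H](c3cc(OC)c(OC)c(OC)c3)Oc2c1
F12 | step 8 | ethyl (2E)-3-[(2R,3R)-5-methoxy-3-methyl-2-(3,4,5-trimethoxyphenyl)-2,3-dihydro-1,4-benzodioxin-7-yl]prop-2-enoate | COc1cc([C@H]2Oc3cc(/C=C/C(=O)OCC)cc(OC)c3O[C@@H]2C)cc(OC)c1OC
F13 | step 8 | (2E)-3-[(2R,3R)-5-methoxy-3-methyl-2-(3,4,5-trimethoxyphenyl)-2,3-dihydro-1,4-benzodioxin-7-yl]prop-2-en-1-ol | COc1cc([C@H]2Oc3cc(/C=C/CO)cc(OC)c3O[C@@H]2C)cc(OC)c1OC
A1 | alternative 1 | (4S,5S)-2-{(1S)-1-[2-bromo-4-(1,3-dioxolan-2-yl)-6-methoxyphenoxy]ethyl}-4,5-dicyclohexyl-1,3,2-dioxaborolane | C[C@@H](Oc1c(Br)cc(C2OCCO2)cc1OC)B1O[C@@H](C2CCCCC2)[C@H](C2CCCCC2)O1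
A2 | alternative 1 | (4S,5S)-2-[(1R,2R)-2-(2-bromo-4-(1,3-dioxolan-2-yl)-6-methoxyphenoxy)-1-(3,4,5-trimethoxyphenyl)propyl]-4,5-dicyclohexyl-1,3,2-dioxaborolane | C[C@@H](Oc1c(Br)cc(C2OCCO2)cc1OC)[C@@H](c1cc(OC)c(OC)c(OC)c1)B1O[C@@H](C2CCCCC2)[C@H](C2CCCCC2)O1
A3 | alternative 2 | 3-hydroxy-5-methoxy-4-{[(2R)-1-(3,4,5-trimethoxyphenyl)propan-2-yl]oxy}benzaldehyde | COc1cc(C[C@@H](C)Oc2c(O)cc(C=O)cc2OC)cc(OC)c1OC
A4 | alternative 2 | (2R,3R)-5-methoxy-3-methyl-2-(3,4,5-trimethoxyphenyl)-2,3-dihydro-1,4-benzodioxine-7-carbaldehyde | COc1cc([C@H]2Oc3cc(C=O)cc(OC)c3O[C@@H]2C)cc(OC)c1OC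
A5 | alternative 3 | methyl 7-methoxy-2-methyl-1,3-benzodioxole-5-carboxylate (racemic) | COC(=O)c1cc(OC)c2OC(C)Oc2c1
A6 | alternative 3 | 5-(diazomethyl)-1,2,3-trimethoxybenzene | COc1cc(C=[N+]=[N-])cc(OC)c1OC
A7 | alternative 3 | methyl (2R,3R)-5-methoxy-3-methyl-2-(3,4,5-trimethoxyphenyl)-2,3-dihydro-1,4-benzodioxine-7-carboxylate | COc1cc([C@H]2Oc3cc(C(=O)OC)cc(OC)c3O[C@@H]2C)cc(OC)c1OC
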